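**Plan**

- Cuts (ring numbered C1 = alkylidene carbon, C2 = CH carrying the hydroxypropyl arm, C3 = quaternary C, C4 = CHCH3, C5/C6 = CH2): ring bonds C1–C2 and C3–C4 together in one [4+2] event; the two CH2–CH= bonds of the decadienyl chain (Negishi couplings); the C1–C2 bond of the hydroxypropyl arm (Wittig).
- Enabling feature: C1 is an exocyclic tetrasubstituted alkene carbon whose CHO carbon lies cis to C2, and C2 carries an arm carbon that can be a carboxyl. The sequence alkylidene C–CH2–O–C(=O)–C2–C1 is therefore a latent six-membered lactone (temporary ring), and C1 with C6, C5, C4 is a latent vinylallene.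
- Forward: vinylallenol + (E)-enoic acid → ester → intramolecular Diels–Alder reaction gives the cyclohexene ring and the lactone together → lactone opened, arm extended by two carbons, ring and arm alkenes saturated → side chain (made apart from 3-methylbut-2-enal and but-3-yn-1-ol) joined → reduction, desilylation, allylic oxidation.
- Stereochemistry: ring centres C2, C3, C4 and the Z enal geometry come from the allene axis (anti-SN2′ opening of an alkynyl oxirane made from (S)-2-methylglycidol) and from the E geometries of diene and dienophile. The carbinol comes from catalytic asymmetric propargylation, the epoxide from hydroxyl-directed threo epoxidation, and both E trisubstituted chain alkenes from syn-carboalumination.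

Key step: step 6

Assumption: in step 12 the (S)-configured phosphoric acid is taken to give the (S)-carbinol with this enal, by analogy with the usual facial sense of this catalyst class; the mirror-image catalyst would be used if the sense is opposite.

**Route**

Step 1
Reactants: 1 (S)-2-methylglycidol, [(2S)-2-methyloxiran-2-yl]methanol
Product: 2 (2R)-2-methyloxirane-2-carbaldehyde
Conditions: PhI(OAc)2, 2,2,6,6-tetramethylpiperidin-1-oxyl (cat.), CH2Cl2, 0 °C to rt; used as a solution
Reagents that add atoms: none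
Why: Oxoammonium-mediated alcohol oxidation (2,2,6,6-tetramethylpiperidin-1-oxyl/PhI(OAc)2) should stop at the aldehyde, and the quaternary α-carbon cannot epimerise (the descriptor changes only through the priority rules).

Step 2
Reactants: 2 (2R)-2-methyloxirane-2-carbaldehyde
Product: 3 (2S)-2-ethynyl-2-methyloxirane
Conditions: dimethyl (1-diazo-2-oxopropyl)phosphonate, K2CO3, MeOH, 0 °C to rt
Reagents that add atoms: dimethyl (1-diazo-2-oxopropyl)phosphonate, CC(=O)C(=[N+]=[N-])P(=O)(OC)OC
Why: Seyferth–Gilbert homologation with the Ohira–Bestmann reagent should convert the non-enolisable aldehyde into the terminal alkyne under mild base that leaves the 2,2-disubstituted oxirane intact.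

Step 3
Reactants: 3 (2S)-2-ethynyl-2-methyloxirane; 4 (E)-prop-1-en-1-ylboronic acid
Product: 5 (aS,5E)-2-methylhepta-2,3,5-trien-1-ol
Conditions: Pd(PPh3)4 (5 mol%), THF/H2O, rt to 40 °C
Reagents that add atoms: none
Why: Palladium-catalysed anti-SN2′ coupling of a propargylic oxirane with a boronic acid: zerovalent palladium opens the oxirane anti to the C–O bond to an allenylpalladium alkoxide, and transmetalation and reductive elimination with retention should turn the centre of 3 into the aS axis, the E alkene coming unchanged from 4.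

Step 4
Reactants: 6 tert-butyl(but-3-yn-1-yloxy)dimethylsilane
Product: 9 (2E)-5-(tert-butyldimethylsilyloxy)-3-methylpent-2-enoic acid, via alkenyldimethylalane 7 (not isolated), via lithium alkenylaluminate 8 (not isolated)
Conditions: AlMe3, Cp2ZrCl2 (0.2 equiv), CH2Cl2, 0 °C to rt; n-BuLi, THF, −78 °C; CO2; 1 M HCl, 0 °C
Reagents that add atoms: trimethylaluminium, C[Al](C)C; carbon dioxide, O=C=O
Why: Zirconium-catalysed syn-carboalumination (Negishi) places methyl on the internal and aluminium on the terminal alkyne carbon, and carboxylation of the derived aluminate with retention should give the (E)-3-methyl-2-enoic acid.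

Step 5
Reactants: 9 (2E)-5-(tert-butyldimethylsilyloxy)-3-methylpent-2-enoic acid; 5 (aS,5E)-2-methylhepta-2,3,5-trien-1-ol
Product: 10 (aS,5E)-2-methylhepta-2,3,5-trien-1-yl (2E)-5-(tert-butyldimethylsilyloxy)-3-methylpent-2-enoate
Conditions: N,N′-dicyclohexylcarbodiimide, 4-(dimethylamino)pyridine (cat.), CH2Cl2, 0 °C to rt
Reagents that add atoms: none
Why: Steglich esterification should join the primary allenyl carbinol and the acid without touching the allene axis or the enoate geometry.

Step 6
Reactants: 10 (aS,5E)-2-methylhepta-2,3,5-trien-1-yl (2E)-5-(tert-butyldimethylsilyloxy)-3-methylpent-2-enoate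
Product: 11 (7R,8R,8aS)-8-[2-(tert-butyldimethylsilyloxy)ethyl]-4,7,8-trimethyl-3,7,8,8a-tetrahydro-1H-isochromen-1-one
Conditions: PhMe (0.01 M), 2,6-di-tert-butyl-4-methylphenol (cat.), 140 °C, sealed tube
Reagents that add atoms: none
Why: Thermal intramolecular Diels–Alder reaction: the s-cis vinylallene (propenyl C=C plus the allene C=C nearer to it) is the diene, the tethered (E)-enoate C=C the dienophile, and the two sigma bonds (alkylidene carbon to the CH next to the carbonyl, and CHCH3 to the quaternary carbon) form in one concerted, asynchronous [4+2] step, whose closest known relatives are intramolecular cycloadditions of vinylallenes tethered through the distal allene carbon, which pass the axial chirality on to the new ring. The cyclohexene closes by suprafacial [4π+2π] addition and the temporary δ-lactone closes with it as the six-membered ring of a four-atom (C, C, O, C=O) tether, so that the remaining allene C=C becomes the exocyclic alkene with its CH2O carbon held cis to the ring-fusion CH, which is the Z geometry of the target enal. Because the tether can span only with the acyl carbon exo, the CH2CH2OSi arm on the quaternary carbon is endo and ends up cis to the outside methyl of the (E)-propenyl terminus, while the (E)-enoate places the quaternary methyl cis to the acyl carbon: the three contiguous centres get their relative configuration from the two alkene geometries plus the tether. Their absolute configuration comes from the aS allene axis, since the dienophile can reach only the diene face that carries the CH2O arm. Regio- and site-selectivity are fixed by the ester link; what the step needs is rate against bimolecular dimerisation of the vinylallene, which high dilution and the strain released at the sp carbon should secure.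

Step 7
Reactants: 11 (7R,8R,8aS)-8-[2-(tert-butyldimethylsilyloxy)ethyl]-4,7,8-trimethyl-3,7,8,8a-tetrahydro-1H-isochromen-1-one
Product: 12 (7R,8R,8aS)-8-(2-bromoethyl)-4,7,8-trimethyl-3,7,8,8a-tetrahydro-1H-isochromen-1-one
Conditions: Ph3PBr2, CH2Cl2, 0 °C to rt
Reagents that add atoms: dibromotriphenylphosphorane, BrP(Br)(c1ccccc1)(c1ccccc1)c1ccccc1
Why: Appel-type exchange of a primary silyl ether for bromide with Ph3PBr2 (oxyphosphonium, then SN2 by bromide) is neutral and installs the handle for the later zinc reagent while the allylic oxygen is still tied up in the lactone.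

Step 8
Reactants: 12 (7R,8R,8aS)-8-(2-bromoethyl)-4,7,8-trimethyl-3,7,8,8a-tetrahydro-1H-isochromen-1-one
Product: 13 (7R,8R,8aS)-8-(2-bromoethyl)-4,7,8-trimethyl-3,7,8,8a-tetrahydro-1H-isochromen-1-ol (lactol, both epimers at the hemiacetal carbon)
Conditions: i-Bu2AlH (1.1 equiv), CH2Cl2, −78 °C; aq. potassium sodium tartrate
Reagents that add atoms: none
Why: Partial hydride reduction of the lactone should stop at the aluminium hemiacetal at −78 °C and leave the alkyl bromide and the diene alone.

Step 9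
Reactants: 13 the lactol; 14 ethyl 2-(triphenylphosphoranylidene)acetate
Product: 15 ethyl (2E)-3-[(1S,5R,6R)-6-(2-bromoethyl)-2-[(2Z)-1-hydroxypropan-2-ylidene]-5,6-dimethylcyclohex-3-en-1-yl]prop-2-enoate
Conditions: 14 (2.5 equiv), PhCO2H (cat.), CH2Cl2, rt
Reagents that add atoms: none
Why: Wittig olefination of the ring-opened hydroxy aldehyde with the stabilised ylide should give the (E)-enoate (the last two carbons of the arm) and free the allylic CH2OH, whose Z relation to the ring CH is inherited from the lactone; the weakly basic ylide should not epimerise the α-centre.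

Step 10
Reactants: 15 the bromo dienyl enoate
Product: 16 ethyl 3-[(1S,2R,3R)-2-(2-bromoethyl)-6-[(2Z)-1-hydroxypropan-2-ylidene]-2,3-dimethylcyclohexyl]propanoate
Conditions: H2 (3 atm), RhCl(PPh3)3 (10 mol%), PhH/EtOH, rt
Reagents that add atoms: none
Why: Homogeneous catalytic hydrogenation with RhCl(PPh3)3 should saturate the two 1,2-disubstituted C=C bonds (ring alkene and enoate) while the tetrasubstituted exocyclic alkene and the C–Br bond stay inert; no stereocentre is formed.

Step 11
Reactants: 16 the hydroxy ester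
Product: 17 ethyl 3-[(1S,2R,3R)-2-(2-bromoethyl)-6-[(2Z)-1-(tert-butyldimethylsilyloxy)propan-2-ylidene]-2,3-dimethylcyclohexyl]propanoate
Conditions: TBSCl, imidazole, CH2Cl2, 0 °C to rt
Reagents that add atoms: tert-butyldimethylsilyl chloride, CC(C)(C)[Si](C)(C)Cl
Why: Silyl ether formation at the primary allylic alcohol removes the only acidic proton before the organozinc chemistry of step 21.

Step 12
Reactants: 18 3-methylbut-2-enal; 19 4,4,5,5-tetramethyl-2-(propa-1,2-dien-1-yl)-1,3,2-dioxaborolane
Product: 20 (4S)-6-methylhept-5-en-1-yn-4-ol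
Conditions: (S)-3,3′-bis(2,4,6-triisopropylphenyl)-1,1′-binaphthyl-2,2′-diyl hydrogen phosphate (5 mol%), 4 Å molecular sieves, PhMe, 0 °C; aqueous work-up
Reagents that add atoms: none
Why: Chiral Brønsted acid-catalysed propargylboration of the aldehyde with the allenylboronate through a closed six-membered SE2′ transition state, in which the catalyst selects the aldehyde face and so sets the S carbinol centre.

Step 13
Reactants: 20 (4S)-6-methylhept-5-en-1-yn-4-ol
Product: 21 tert-butyldimethyl{[(4S)-6-methylhept-5-en-1-yn-4-yl]oxy}silane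
Conditions: TBSCl, imidazole, DMF, rt
Reagents that add atoms: tert-butyldimethylsilyl chloride, CC(C)(C)[Si](C)(C)Cl
Why: Silyl ether formation keeps the ionisable allylic alkoxide away from the Lewis acidic carboalumination medium.

Step 14
Reactants: 21 the silyl ether
Product: 23 tert-butyl{[(1E,4S)-1-iodo-2,6-dimethylhepta-1,5-dien-4-yl]oxy}dimethylsilane, via alkenyldimethylalane 22 (not isolated)
Conditions: AlMe3, Cp2ZrCl2 (0.25 equiv), CH2Cl2, 0 °C to rt; then I2, THF, −30 °C
Reagents that add atoms: trimethylaluminium, C[Al](C)C; iodine, [I][I]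
Why: Zirconium-catalysed syn-carboalumination (Negishi) of the terminal alkyne (the trisubstituted alkene does not react) followed by iodinolysis with retention should give the (E)-2-methyl-1-iodoalkene.

Step 15
Reactants: 23 the iodo silyl ether
Product: 24 (1E,4S)-1-iodo-2,6-dimethylhepta-1,5-dien-4-ol
Conditions: Bu4NF, THF, 0 °C
Reagents that add atoms: none
Why: Fluoride desilylation frees the allylic hydroxyl that has to direct the epoxidation.

Step 16
Reactants: 24 the iodo dienol
Product: 25 (1S,3E)-1-[(2R)-3,3-dimethyloxiran-2-yl]-4-iodo-3-methylbut-3-en-1-ol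
Conditions: 3-chloroperbenzoic acid, NaHCO3, CH2Cl2, 0 °C
Reagents that add atoms: 3-chloroperbenzoic acid, OOC(=O)c1cccc(Cl)c1
Why: Hydroxyl-directed peracid (Prilezhaev) epoxidation: allylic 1,3-strain with the cis methyl holds the carbinol H in the alkene plane and hydrogen bonding delivers oxygen syn to OH, which should give the threo (1S,2′R) epoxy alcohol, the iodoalkene being too electron-poor to compete.

Step 17
Reactants: 25 the epoxy alcohol
Product: 26 tert-butyl{[(1S,3E)-1-[(2R)-3,3-dimethyloxiran-2-yl]-4-iodo-3-methylbut-3-en-1-yl]oxy}dimethylsilane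
Conditions: TBSCl, imidazole, DMF, rt to 40 °C
Reagents that add atoms: tert-butyldimethylsilyl chloride, CC(C)(C)[Si](C)(C)Cl
Why: Silyl ether formation blocks Payne rearrangement and O–H reactivity in the later organometallic and basic steps.

Step 18
Reactants: 27 but-3-yn-1-ol
Product: 29 (3E)-4-bromo-3-methylbut-3-en-1-ol, via alkenylalane alkoxide 28 (not isolated)
Conditions: AlMe3 (3 equiv), Cp2ZrCl2 (0.25 equiv), CH2Cl2, 0 °C to rt; then NBS, THF, −30 to 0 °C; aqueous work-up
Reagents that add atoms: trimethylaluminium, C[Al](C)C; N-bromosuccinimide, O=C1CCC(=O)N1Br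
Why: Zirconium-catalysed syn-carboalumination (Negishi) of the aluminium alkoxide of the butynol and bromination of the alkenyl–Al bond with retention should give the (E)-bromoalkene.

Step 19
Reactants: 29 (3E)-4-bromo-3-methylbut-3-en-1-ol
Product: 30 (1E)-1-bromo-4-iodo-2-methylbut-1-ene
Conditions: I2, PPh3, imidazole, CH2Cl2, 0 °C
Reagents that add atoms: iodine, [I][I]
Why: Appel iodination converts the primary alcohol into the iodide by SN2 on the oxyphosphonium ion, without touching the bromoalkene.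

Step 20
Reactants: 30 (1E)-1-bromo-4-iodo-2-methylbut-1-ene; 26 the epoxy iodoalkene
Product: 32 tert-butyl{[(1S,3E,7E)-8-bromo-1-[(2R)-3,3-dimethyloxiran-2-yl]-3,7-dimethylocta-3,7-dien-1-yl]oxy}dimethylsilane, via alkylzinc iodide 31 (not isolated)
Conditions: Zn dust (activated), THF, 35 °C; then 26, Pd(PPh3)4 (5 mol%), THF, rt
Reagents that add atoms: none
Why: Negishi coupling: zinc inserts only into the alkyl C–I bond and zerovalent palladium adds to the alkenyl iodide of 26 much faster than to either alkenyl bromide, so the sp3–sp2 bond should form with retention of the E geometry and the bromoalkene survives as the next handle.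

Step 21
Reactants: 17 the ring bromide; 32 the chain bromoalkene
Product: 34 ethyl 3-[(1S,2R,3R)-6-[(2Z)-1-(tert-butyldimethylsilyloxy)propan-2-ylidene]-2-{(3E,7E,10S)-10-(tert-butyldimethylsilyloxy)-10-[(2R)-3,3-dimethyloxiran-2-yl]-4,8-dimethyldeca-3,7-dien-1-yl}-2,3-dimethylcyclohexyl]propanoate, via alkylzinc bromide 33 (not isolated)
Conditions: Zn dust, LiCl, THF, 50 °C; then 32, Pd(OAc)2 (5 mol%), 2-dicyclohexylphosphino-2′,6′-dimethoxybiphenyl (10 mol%), THF/N-methylpyrrolidone, 40 °C
Reagents that add atoms: none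
Why: Negishi coupling of the primary alkylzinc bromide with the alkenyl bromide (retention of E geometry) joins ring and chain, the ester, silyl ethers and hindered epoxide being tolerated by the organozinc.

Step 22
Reactants: 34 the coupled ester
Product: 35 3-[(1S,2R,3R)-6-[(2Z)-1-(tert-butyldimethylsilyloxy)propan-2-ylidene]-2-{(3E,7E,10S)-10-(tert-butyldimethylsilyloxy)-10-[(2R)-3,3-dimethyloxiran-2-yl]-4,8-dimethyldeca-3,7-dien-1-yl}-2,3-dimethylcyclohexyl]propan-1-ol
Conditions: i-Bu2AlH (2.5 equiv), CH2Cl2, −78 to −40 °C; aq. potassium sodium tartrate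
Reagents that add atoms: none
Why: Hydride reduction of the ethyl ester with i-Bu2AlH gives the primary alcohol at low temperature, where the trisubstituted epoxide should not be opened.

Step 23
Reactants: 35 the bis-silyl ether
Product: 36 (2Z)-2-[(2S,3R,4R)-3-{(3E,7E,10S)-10-[(2R)-3,3-dimethyloxiran-2-yl]-10-hydroxy-4,8-dimethyldeca-3,7-dien-1-yl}-2-(3-hydroxypropyl)-3,4-dimethylcyclohexylidene]propan-1-ol
Conditions: Bu4NF, AcOH (1:1), THF, rt
Reagents that add atoms: none
Why: Buffered fluoride desilylation should remove both silyl ethers without alkoxide-driven Payne rearrangement of the epoxy alcohol.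

Step 24
Reactants: 36 the triol
Product: 37 CNP0208461.1, (2Z)-2-[(2S,3R,4R)-3-{(3E,7E,10S)-10-[(2R)-3,3-dimethyloxiran-2-yl]-10-hydroxy-4,8-dimethyldeca-3,7-dien-1-yl}-2-(3-hydroxypropyl)-3,4-dimethylcyclohexylidene]propanal
Conditions: MnO2 (activated, excess), CH2Cl2, rt
Reagents that add atoms: none
Why: MnO2 allylic oxidation should convert only the allylic primary alcohol into the enal, leaving the saturated primary and the secondary hydroxyl untouched and the Z geometry unchanged.

**Compound list**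

1 | (S)-2-methylglycidol, [(2S)-2-methyloxiran-2-yl]methanol | OC[C@@]1(C)CO1 | starting material
2 | (2R)-2-methyloxirane-2-carbaldehyde | O=C[C@@]1(C)CO1 | intermediate
3 | (2S)-2-ethynyl-2-methyloxirane | C#C[C@@]1(C)CO1 | intermediate
4 | (E)-prop-1-en-1-ylboronic acid | C/C=C/B(O)O | starting material
5 | (aS,5E)-2-methylhepta-2,3,5-trien-1-ol | OCC(C)=[C@@]=C([H])/C=C/C | intermediate
6 | tert-butyl(but-3-yn-1-yloxy)dimethylsilane | C#CCCO[Si](C)(C)C(C)(C)C | starting material
7 | [(1E)-4-(tert-butyldimethylsilyloxy)-2-methylbut-1-en-1-yl]dimethylalane | C[Al](C)/C=C(\C)CCO[Si](C)(C)C(C)(C)C | intermediate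
8 | lithium butyl[(1E)-4-(tert-butyldimethylsilyloxy)-2-methylbut-1-en-1-yl]dimethylaluminate | [Li+].CCCC[Al-](C)(C)/C=C(\C)CCO[Si](C)(C)C(C)(C)C | intermediate
9 | (2E)-5-(tert-butyldimethylsilyloxy)-3-methylpent-2-enoic acid | OC(=O)/C=C(\C)CCO[Si](C)(C)C(C)(C)C | intermediate
10 | (aS,5E)-2-methylhepta-2,3,5-trien-1-yl (2E)-5-(tert-butyldimethylsilyloxy)-3-methylpent-2-enoate | CC(C)(C)[Si](C)(C)OCC/C(C)=C/C(=O)OCC(C)=[C@@]=C([H])/C=C/C | intermediate
11 | (7R,8R,8aS)-8-[2-(tert-butyldimethylsilyloxy)ethyl]-4,7,8-trimethyl-3,7,8,8a-tetrahydro-1H-isochromen-1-one | O=C1OCC(C)=C2C=C[C@@H](C)[C@@](C)(CCO[Si](C)(C)C(C)(C)C)[C@H]12 | intermediate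
12 | (7R,8R,8aS)-8-(2-bromoethyl)-4,7,8-trimethyl-3,7,8,8a-tetrahydro-1H-isochromen-1-one | O=C1OCC(C)=C2C=C[C@@H](C)[C@@](C)(CCBr)[C@H]12 | intermediate
13 | (7R,8R,8aS)-8-(2-bromoethyl)-4,7,8-trimethyl-3,7,8,8a-tetrahydro-1H-isochromen-1-ol (both hemiacetal epimers) | OC1OCC(C)=C2C=C[C@@H](C)[C@@](C)(CCBr)[C@H]12 | intermediate
14 | ethyl 2-(triphenylphosphoranylidene)acetate | CCOC(=O)C=P(c1ccccc1)(c1ccccc1)c1ccccc1 | starting material
15 | ethyl (2E)-3-[(1S,5R,6R)-6-(2-bromoethyl)-2-[(2Z)-1-hydroxypropan-2-ylidene]-5,6-dimethylcyclohex-3-en-1-yl]prop-2-enoate | C/C(CO)=C1\C=C[C@@H](C)[C@@](C)(CCBr)[C@@H]1/C=C/C(=O)OCC | intermediate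
16 | ethyl 3-[(1S,2R,3R)-2-(2-bromoethyl)-6-[(2Z)-1-hydroxypropan-2-ylidene]-2,3-dimethylcyclohexyl]propanoate | C/C(CO)=C1\CC[C@@H](C)[C@@](C)(CCBr)[C@@H]1CCC(=O)OCC | intermediate
17 | ethyl 3-[(1S,2R,3R)-2-(2-bromoethyl)-6-[(2Z)-1-(tert-butyldimethylsilyloxy)propan-2-ylidene]-2,3-dimethylcyclohexyl]propanoate | C/C(CO[Si](C)(C)C(C)(C)C)=C1\CC[C@@H](C)[C@@](C)(CCBr)[C@@H]1CCC(=O)OCC | intermediate
18 | 3-methylbut-2-enal | CC(C)=CC=O | starting material
19 | 4,4,5,5-tetramethyl-2-(propa-1,2-dien-1-yl)-1,3,2-dioxaborolane | C=C=CB1OC(C)(C)C(C)(C)O1 | starting material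
20 | (4S)-6-methylhept-5-en-1-yn-4-ol | C#CC[C@H](O)C=C(C)C | intermediate
21 | tert-butyldimethyl{[(4S)-6-methylhept-5-en-1-yn-4-yl]oxy}silane | C#CC[C@H](O[Si](C)(C)C(C)(C)C)C=C(C)C | intermediate
22 | [(1E,4S)-4-(tert-butyldimethylsilyloxy)-2,6-dimethylhepta-1,5-dien-1-yl]dimethylalane | C[Al](C)/C=C(\C)C[C@H](O[Si](C)(C)C(C)(C)C)C=C(C)C | intermediate
23 | tert-butyl{[(1E,4S)-1-iodo-2,6-dimethylhepta-1,5-dien-4-yl]oxy}dimethylsilane | I/C=C(\C)C[C@H](O[Si](C)(C)C(C)(C)C)C=C(C)C | intermediate
24 | (1E,4S)-1-iodo-2,6-dimethylhepta-1,5-dien-4-ol | I/C=C(\C)C[C@H](O)C=C(C)C | intermediate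
25 | (1S,3E)-1-[(2R)-3,3-dimethyloxiran-2-yl]-4-iodo-3-methylbut-3-en-1-ol | I/C=C(\C)C[C@H](O)[C@H]1OC1(C)C | intermediate
26 | tert-butyl{[(1S,3E)-1-[(2R)-3,3-dimethyloxiran-2-yl]-4-iodo-3-methylbut-3-en-1-yl]oxy}dimethylsilane | I/C=C(\C)C[C@H](O[Si](C)(C)C(C)(C)C)[C@H]1OC1(C)C | intermediate
27 | but-3-yn-1-ol | C#CCCO | starting material
28 | dimethylaluminium (3E)-4-(dimethylalumanyl)-3-methylbut-3-en-1-olate | C[Al](C)OCC/C(C)=C/[Al](C)C | intermediate
29 | (3E)-4-bromo-3-methylbut-3-en-1-ol | OCC/C(C)=C/Br | intermediate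
30 | (1E)-1-bromo-4-iodo-2-methylbut-1-ene | ICC/C(C)=C/Br | intermediate
31 | [(3E)-4-bromo-3-methylbut-3-en-1-yl](iodo)zinc | I[Zn]CC/C(C)=C/Br | intermediate
32 | tert-butyl{[(1S,3E,7E)-8-bromo-1-[(2R)-3,3-dimethyloxiran-2-yl]-3,7-dimethylocta-3,7-dien-1-yl]oxy}dimethylsilane | Br/C=C(\C)CC/C=C(\C)C[C@H](O[Si](C)(C)C(C)(C)C)[C@H]1OC1(C)C | intermediate
33 | alkylzinc bromide of 17 (C–Br replaced by C–ZnBr, otherwise unchanged) | C/C(CO[Si](C)(C)C(C)(C)C)=C1\CC[C@@H](C)[C@@](C)(CC[Zn]Br)[C@@H]1CCC(=O)OCC | intermediate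
34 | ethyl 3-[(1S,2R,3R)-6-[(2Z)-1-(tert-butyldimethylsilyloxy)propan-2-ylidene]-2-{(3E,7E,10S)-10-(tert-butyldimethylsilyloxy)-10-[(2R)-3,3-dimethyloxiran-2-yl]-4,8-dimethyldeca-3,7-dien-1-yl}-2,3-dimethylcyclohexyl]propanoate | C/C(CO[Si](C)(C)C(C)(C)C)=C1\CC[C@@H](C)[C@@](C)(CC/C=C(\C)CC/C=C(\C)C[C@H](O[Si](C)(C)C(C)(C)C)[C@H]2OC2(C)C)[C@@H]1CCC(=O)OCC | intermediate
35 | the propan-1-ol corresponding to ester 34 (both silyl ethers retained) | C/C(CO[Si](C)(C)C(C)(C)C)=C1\CC[C@@H](C)[C@@](C)(CC/C=C(\C)CC/C=C(\C)C[C@H](O[Si](C)(C)C(C)(C)C)[C@H]2OC2(C)C)[C@@H]1CCCO | intermediate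
36 | (2Z)-2-[(2S,3R,4R)-3-{(3E,7E,10S)-10-[(2R)-3,3-dimethyloxiran-2-yl]-10-hydroxy-4,8-dimethyldeca-3,7-dien-1-yl}-2-(3-hydroxypropyl)-3,4-dimethylcyclohexylidene]propan-1-ol | C/C(CO)=C1\CC[C@@H](C)[C@@](C)(CC/C=C(\C)CC/C=C(\C)C[C@H](O)[C@H]2OC2(C)C)[C@@H]1CCCO | intermediate
37 | CNP0208461.1, (2Z)-2-[(2S,3R,4R)-3-{(3E,7E,10S)-10-[(2R)-3,3-dimethyloxiran-2-yl]-10-hydroxy-4,8-dimethyldeca-3,7-dien-1-yl}-2-(3-hydroxypropyl)-3,4-dimethylcyclohexylidene]propanal | C/C(C=O)=C1\CC[C@@H](C)[C@@](C)(CC/C=C(\C)CC/C=C(\C)C[C@H](O)[C@H]2OC2(C)C)[C@@H]1CCCO | target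

**Count and risks**

Total step count: 24. Longest linear sequence: 14 steps (1, 2, 3, 5–11, 21–24).

Steps most likely to fail:

1. Step 6. The cycloaddition may be too slow against bimolecular dimerisation and thermal decay of the vinylallene, because the ester tether must reach its less favoured s-cis form and the dienophile is β,β-disubstituted. The fallback runs the same tethered [4+2] as an ionic Diels–Alder reaction one oxidation level lower; it sets out from acid 9 and allenol 5 and comes back at lactone 11. Acid 9 is reduced with LiAlH4 to (2E)-5-(tert-butyldimethylsilyloxy)-3-methylpent-2-en-1-ol F1, oxidised with MnO2 to the enal F2 and converted with HC(OMe)3 and pyridinium p-toluenesulfonate into the dimethyl acetal F3. Exchange of one methoxy group for allenol 5 (pyridinium p-toluenesulfonate, PhH, removal of MeOH) gives the mixed acetal F4. Me3SiOTf (cat.) with 2,6-di-tert-butyl-4-methylpyridine in CH2Cl2 at −78 °C ionises F4 to a vinyl oxocarbenium ion, a much stronger dienophile, which should close the same two bonds through the same exo-tether geometry to the cyclic methyl acetal F5. Mild aqueous acid gives the lactol F6, and Ag2CO3 on Celite oxidises it to 11.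

2. Step 3. Material may be lost through the volatility and ready self-cycloaddition of the small free vinylallenol, and the 2,3-allenol may cycloisomerise under palladium. The fallback forms the allene only after the ester is in place; it sets out from oxirane 3 and acid 9 and comes back at ester 10, replacing steps 3 and 5. Acid 9 opens oxirane 3 at the CH2 carbon (Bu4NBr cat., MeCN, 60 °C) to the hydroxy ester F7. The tertiary propargylic alcohol is converted into its methyl carbonate F8 (LiN(SiMe3)2, ClCO2Me, THF, −78 °C). Pd(PPh3)4-catalysed anti-SN2′ coupling of F8 with boronic acid 4 should then give 10 directly; the C–O bond that leaves is the one that leaves in 3, so the same aS axis results.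

3. Step 21. The zinc halides formed in the warm coupling may open or rearrange the trisubstituted epoxide. The fallback installs the epoxide last; it sets out from iodide 23 (with zinc reagents 31 and 33) and comes back at the target 37. Iodide 23 is coupled with 31 to the bromotriene F9, and F9 with 33 to the ester F10. i-Bu2AlH gives the alcohol F11, and pyridinium p-toluenesulfonate in MeOH removes only the primary allylic silyl ether to give the diol F12. MnO2 gives the enal F13 and Bu4NF frees the secondary allylic alcohol F14. VO(acac)2/t-BuOOH should then epoxidise only the alkene allylic to that hydroxyl, syn to OH in the conformer fixed by allylic 1,3-strain, to give 37.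

Further compounds
F1 | step 6 | (2E)-5-(tert-butyldimethylsilyloxy)-3-methylpent-2-en-1-ol | OC/C=C(\C)CCO[Si](C)(C)C(C)(C)C
F2 | step 6 | (2E)-5-(tert-butyldimethylsilyloxy)-3-methylpent-2-enal | O=C/C=C(\C)CCO[Si](C)(C)C(C)(C)C
F3 | step 6 | tert-butyl{[(3E)-5,5-dimethoxy-3-methylpent-3-en-1-yl]oxy}dimethylsilane | COC(OC)/C=C(\C)CCO[Si](C)(C)C(C)(C)C
F4 | step 6 | mixed methyl (aS,5E)-2-methylhepta-2,3,5-trien-1-yl acetal of F2 (both acetal epimers) | COC(OCC(C)=[C@@]=C([H])/C=C/C)/C=C(\C)CCO[Si](C)(C)C(C)(C)C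
F5 | step 6 | (7R,8R,8aS)-8-[2-(tert-butyldimethylsilyloxy)ethyl]-1-methoxy-4,7,8-trimethyl-3,7,8,8a-tetrahydro-1H-isochromene (both acetal epimers) | COC1OCC(C)=C2C=C[C@@H](C)[C@@](C)(CCO[Si](C)(C)C(C)(C)C)[C@H]12
F6 | step 6 | (7R,8R,8aS)-8-[2-(tert-butyldimethylsilyloxy)ethyl]-4,7,8-trimethyl-3,7,8,8a-tetrahydro-1H-isochromen-1-ol (both hemiacetal epimers) | OC1OCC(C)=C2C=C[C@@H](C)[C@@](C)(CCO[Si](C)(C)C(C)(C)C)[C@H]12
F7 | step 3 | (2S)-2-hydroxy-2-methylbut-3-yn-1-yl (2E)-5-(tert-butyldimethylsilyloxy)-3-methylpent-2-enoate | C#C[C@@](O)(C)COC(=O)/C=C(\C)CCO[Si](C)(C)C(C)(C)C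
F8 | step 3 | (2S)-2-[(methoxycarbonyl)oxy]-2-methylbut-3-yn-1-yl (2E)-5-(tert-butyldimethylsilyloxy)-3-methylpent-2-enoate | C#C[C@@](OC(=O)OC)(C)COC(=O)/C=C(\C)CCO[Si](C)(C)C(C)(C)C
F9 | step 21 | {[(4S,6E,10E)-11-bromo-2,6,10-trimethylundeca-2,6,10-trien-4-yl]oxy}(tert-butyl)dimethylsilane | Br/C=C(\C)CC/C=C(\C)C[C@H](O[Si](C)(C)C(C)(C)C)C=C(C)C
F10 | step 21 | ethyl 3-[(1S,2R,3R)-6-[(2Z)-1-(tert-butyldimethylsilyloxy)propan-2-ylidene]-2-[(3E,7E,10S)-10-(tert-butyldimethylsilyloxy)-4,8,12-trimethyltrideca-3,7,11-trien-1-yl]-2,3-dimethylcyclohexyl]propanoate | C/C(CO[Si](C)(C)C(C)(C)C)=C1\CC[C@@H](C)[C@@](C)(CC/C=C(\C)CC/C=C(\C)C[C@H](O[Si](C)(C)C(C)(C)C)C=C(C)C)[C@@H]1CCC(=O)OCC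
F11 | step 21 | the propan-1-ol corresponding to ester F10 (both silyl ethers retained) | C/C(CO[Si](C)(C)C(C)(C)C)=C1\CC[C@@H](C)[C@@](C)(CC/C=C(\C)CC/C=C(\C)C[C@H](O[Si](C)(C)C(C)(C)C)C=C(C)C)[C@@H]1CCCO
F12 | step 21 | (2Z)-2-[(2S,3R,4R)-3-[(3E,7E,10S)-10-(tert-butyldimethylsilyloxy)-4,8,12-trimethyltrideca-3,7,11-trien-1-yl]-2-(3-hydroxypropyl)-3,4-dimethylcyclohexylidene]propan-1-ol | C/C(CO)=C1\CC[C@@H](C)[C@@](C)(CC/C=C(\C)CC/C=C(\C)C[C@H](O[Si](C)(C)C(C)(C)C)C=C(C)C)[C@@H]1CCCO
F13 | step 21 | (2Z)-2-[(2S,3R,4R)-3-[(3E,7E,10S)-10-(tert-butyldimethylsilyloxy)-4,8,12-trimethyltrideca-3,7,11-trien-1-yl]-2-(3-hydroxypropyl)-3,4-dimethylcyclohexylidene]propanal | C/C(C=O)=C1\CC[C@@H](C)[C@@](C)(CC/C=C(\C)CC/C=C(\C)C[C@H](O[Si](C)(C)C(C)(C)C)C=C(C)C)[C@@H]1CCCO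
F14 | step 21 | (2Z)-2-[(2S,3R,4R)-3-[(3E,7E,10S)-10-hydroxy-4,8,12-trimethyltrideca-3,7,11-trien-1-yl]-2-(3-hydroxypropyl)-3,4-dimethylcyclohexylidene]propanal | C/C(C=O)=C1\CC[C@@H](C)[C@@](C)(CC/C=C(\C)CC/C=C(\C)C[C@H](O)C=C(C)C)[C@@H]1CCCO
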